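# Hansforester J: proposed total synthesis through a Michael–Claisen annulation for ring A

Compound numbers are those of the steps and of the compound list after them.

Assumption: compound 8 is drawn as its triketo tautomer although it should exist largely as an enol, and its two ring stereocentres are left undefined because both have vanished by compound 10. Compounds 1, 4, 6 and 19 and all reagents are taken as purchased.

## Analysis of the target

Hansforester J (23) is an open chain of four C4 units held by three ester bonds: a 1-(3,5-dihydroxyphenyl)propan-2-ol (ring A, unit 1), a 3-hydroxybutanoate (unit 2), a 2,4-dihydroxy-6-(2-hydroxypropyl)benzoate (ring C, unit 3) and a terminal 3-hydroxybutanoate (unit 4). All four stereocentres are isolated methyl carbinols of R configuration, too far apart for one to control another, so each has to be brought in with a building block of fixed configuration. The molecule is sensitive in three places: the 3-aroyloxybutanoate of unit 2 loses the carboxylate by E1cB elimination under base, a free 2-hydroxypropyl group next to the ring C carboxyl closes to a six-membered lactone, and the free resorcinols are nucleophilic and easily oxidised. The difficulty lies in forming three esters in the right order, one of them a 2,6-disubstituted benzoate of a secondary alcohol, while five hydroxyls are kept apart. The strategy rests on ring A being a 5-alkylresorcinol, that is, an aromatised 5-alkylcyclohexane-1,3-dione. Its C1, the benzylic CH2 and the carbinol carbon are C1, C2 and C3 of (R)-3-hydroxybutanoate. Ring C is the same resorcinol with one more carbon, the carboxyl, between the side chain and a hydroxyl, so the alcohol built for ring A (13) can also be the source of ring C.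

## Retrosynthetic reasoning

23 to 22. All five hydroxyls are masked as benzyl ethers and released together by a final hydrogenolysis. None of the three ester C–O bonds is benzylic, so they survive, and the finished ester chain never meets acid or base.

22 to 13 and 21. The acyl C–O bond between units 1 and 2 is cut. It is the only ester whose acid partner is an unhindered aliphatic acid, and the cut returns the ring A alcohol 13 intact. The forward reaction has to acylate a secondary alcohol with the β-aroyloxy acid 21 without eliminating the aroyloxy group.

21 to 18 and 19, through 20. At the ring C ester the alkyl C–O bond is cut, not the acyl C–O bond, because the di-ortho-substituted acid 18 resists attack at its carbonyl carbon. A Mitsunobu reaction lets the carboxylate act as the nucleophile. It inverts the carbinol, so the S hydroxy ester 19 is needed. The tert-butyl ester of 19 is removed by acid in 20, since base would trigger the elimination named above.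

18 to 15, through 17. The bond between ring C and its carboxyl carbon is cut. Forwards this is an electrophilic formylation ortho to the side chain and para to an ether, followed by oxidation of aldehyde 17. The gain is that ring C falls back onto the ring A series. The side-chain oxygen is already acylated in 15, so the lactone cannot form once the carboxyl appears.

15 to 13 and 14. An ordinary esterification joins units 3 and 4. Acid 14 is the saponified form of benzyl ether 2.

13 to 11, through 12. The carbinol must be free while both phenols carry benzyl groups. It is freed by hydrogenolysis of 11 before the phenols are capped, and triol 12 is then benzylated at the phenols only. A benzyl ether, not a 4-methoxybenzyl ether, is carried on the carbinol for two reasons. Oxidative or acidic removal of a 4-methoxybenzyl group beside the 3,5-dialkoxyphenyl ring would invite closure of the oxocarbenium ion onto that ring (oxa-Pictet–Spengler). The benzyl ether 2 is also the precursor of unit 4.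

11 to 8, through 10. The resorcinol is the dehydro form of dione 10, and 10 is the decarboxylated form of keto ester 8. Decarboxylation comes first, so the oxidation acts on a simple dione and no phenol needs protection while the ring is built.

8 to 5 and 6, the key disconnection. Ring A bonds C1–C2 and C3–C4 are cut. Ring carbons C2 to C6 and both oxygens then come from dimethyl malonate 6 and the acetyl group of enone 5. C1 and the side chain are the unbroken carbon chain of the chiral-pool ester. Forwards, a conjugate addition and a Claisen condensation must run in one flask, passing through adduct 7.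

5 to 1, through 3 and 2. The C=C bond of 5 is cut to aldehyde 3 and the acetonyl ylide 4. Aldehyde 3 is the reduced form of ester 2, the benzyl ether of methyl (R)-3-hydroxybutanoate 1.

## Alternatives that were turned down

Alternative 1: Ring C would be disconnected at both bonds that flank its carboxyl-bearing carbon. The aryne released from 3,5-bis(benzyloxy)-2-iodophenyl triflate A1 would undergo [2+2] cycloaddition with the ketene silyl acetal A2 of O-silylated methyl (R)-3-hydroxybutanoate. This would give the benzocyclobutenone acetal A3, and ring opening of A3 would give the benzoate A4. In its favour, the side chain and the carboxyl carbon are installed in one event, at the benzoate oxidation level, with regiochemistry fixed by the aryne's ether; on this point it is stronger than formylation and oxidation. Against it, A1 takes several steps to make and is opened with an alkyllithium at low temperature. A4 is a hindered methyl benzoate that needs forcing saponification, and once its silyl ether is removed the lactone threatens. The route also makes only ring C, so ring A would need a second synthesis. The chosen strategy gives up the one-step carboxyl installation and in return draws both rings from one annulation of commodity reagents.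

Alternative 2: The ring C carbonyl carbon would be cut from both the arene and the unit 2 oxygen. The aryl iodide A5, the secondary alcohol A6 and carbon monoxide would be joined under palladium–bisphosphine catalysis to give the pentabenzyl ether A7, which is identical with 22. It is the stronger plan in convergence: A5 would come from 15 by iodination and A6 from 13, and formylation, oxidation, the Mitsunobu step and a carboxyl protecting group would all be saved. Against it, a di-ortho-substituted aroyl–palladium species must be intercepted by a hindered secondary alcohol that is also a β-hydroxy ester. That has to happen under amine base and heat, where dehydration or retro-aldol cleavage of A6 and reductive loss of iodine from A5 compete. It also does not say how the resorcinol carbinol itself is made, so it is an end-game variant and not a ring construction. The chosen route spends about three more steps and in return uses reactions that are each established on hindered 2,4-dialkoxy-6-alkylbenzoic acids.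

Alternative 3: Ring A would be cut at C2–C3 and C4–C5. The cyclobutenone A8 and the siloxyalkyne A9 would be heated, so that electrocyclic opening, ketene [2+2] addition, a second opening and 6π closure deliver the phenol A10. In its favour, it reaches the aromatic oxidation level directly and regiospecifically, with no oxidation step; on that point it is stronger than the chosen plan. Against it, A8 needs its own multistep synthesis from a chiral alkyne, and A9 is moisture-sensitive and must be prepared separately. The two phenol oxygens also end up differentiated in A10, which this target does not require. The chosen strategy pays with one oxidation-state adjustment, the aromatisation of 10, and in return needs only malonate, methoxide and one chiral-pool ester that also supplies unit 4.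

Key step: step 4

## Route

Step 1
Reactants: 1 methyl (R)-3-hydroxybutanoate
Product: 2 methyl (R)-3-(benzyloxy)butanoate
Conditions: benzyl 2,2,2-trichloroacetimidate (1.3 equiv), TfOH (5 mol %), CH2Cl2/cyclohexane, 0 °C to rt
Reagents that add atoms: benzyl 2,2,2-trichloroacetimidate, N=C(OCc1ccccc1)C(Cl)(Cl)Cl
Why: Acid-catalysed O-benzylation with the trichloroacetimidate protects the β-hydroxy ester without base, so neither retro-aldol cleavage nor elimination to crotonate can occur; the carbinol C–O bond is not broken and the R configuration is kept.

Step 2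
Reactants: 2 methyl (R)-3-(benzyloxy)butanoate
Product: 3 (R)-3-(benzyloxy)butanal
Conditions: i-Bu2AlH (1.1 equiv), CH2Cl2, −78 °C; MeOH, then aq. KNaC4H4O6
Reagents that add atoms: none
Why: Partial ester reduction with i-Bu2AlH should stop at the aldehyde because the tetrahedral aluminium hemiacetal, chelated by the β-benzyloxy oxygen, persists at −78 °C until the quench; the stereocentre is not α to the carbonyl and cannot epimerise.

Step 3
Reactants: 3 (R)-3-(benzyloxy)butanal; 4 1-(triphenylphosphoranylidene)propan-2-one
Product: 5 (R,E)-6-(benzyloxy)hept-3-en-2-one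
Conditions: 4 (1.3 equiv), THF, reflux
Reagents that add atoms: none
Why: Wittig olefination with the stabilised acetonyl ylide should give the E-enone, and the nearly neutral ylide should not provoke β-elimination of the benzyloxy group from the aldehyde, which is best used crude.

Step 4
Reactants: 5 (R,E)-6-(benzyloxy)hept-3-en-2-one; 6 dimethyl malonate
Product: 8 methyl 6-[(R)-2-(benzyloxy)propyl]-2,4-dioxocyclohexane-1-carboxylate, via Michael adduct 7 (not isolated)
Conditions: NaOMe (1.1 equiv), 6 (1.2 equiv), MeOH, 0 °C to reflux; then cold 1 M HCl to pH 3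
Reagents that add atoms: none
Why: Sodiomalonate adds to C4 of enone 5 (Michael addition) to give adduct 7; methoxide then deprotonates the methyl group of its ketone, and this enolate attacks one malonate ester carbonyl and expels methoxide (Claisen condensation), the final deprotonation of the cyclic β-dicarbonyl pulling every equilibrium forward. The closest known reaction is the malonate annulation of alk-3-en-2-ones that gives dimedone and the 5-alkylcyclohexane-1,3-diones used for 5-alkylresorcinols. The six-membered ring closes in a 6-exo-trig mode, the enolate carbon attacking an ester C=O that lies outside the new ring, so that ring A bond C1–C2 forms in the Michael stage and C3–C4 in the Claisen stage. The two new ring stereocentres, C6 set in the Michael addition without useful induction from the remote ether and the epimerisable C1, are not controlled and need not be, since C1 is lost on decarboxylation and C6 becomes non-stereogenic in dione 10. The step needs 1,4-addition to outrun γ-deprotonation of 5 with vinylogous loss of benzyloxide; a soft stabilised nucleophile, a base charge kept below the malonate charge so that little free methoxide is present, and an alkyl ether as a poor leaving group should secure this, and once 7 has formed the ether is no longer β to any enolisable position. The carbinol centre has no acidifying neighbour and should keep its R configuration.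

Step 5
Reactants: 8 methyl 6-[(R)-2-(benzyloxy)propyl]-2,4-dioxocyclohexane-1-carboxylate
Product: 10 5-[(R)-2-(benzyloxy)propyl]cyclohexane-1,3-dione, via keto acid 9 (not isolated)
Conditions: 2 M aq. NaOH, 90 °C; then HCl to pH 2, 80 °C
Reagents that add atoms: none
Why: Saponification of the ester as its enolate salt and acidification give β-keto acid 9, which should decarboxylate through the usual cyclic transition state on warming; the benzyl ether tolerates hot alkali and dilute acid, and the mixture of ring diastereomers collapses to one compound.

Step 6
Reactants: 10 5-[(R)-2-(benzyloxy)propyl]cyclohexane-1,3-dione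
Product: 11 5-[(R)-2-(benzyloxy)propyl]benzene-1,3-diol
Conditions: I2 (0.2 equiv), DMSO, 80 °C; aq. Na2S2O3
Reagents that add atoms: none
Why: Iodine-mediated oxidative aromatisation: iodination of the dienol at C4, loss of HI to the cyclohexadienone and tautomerisation should give the resorcinol, while DMSO reoxidises HI to I2; the alkyl benzyl ether and the carbinol centre are inert to these conditions.

Step 7
Reactants: 11 5-[(R)-2-(benzyloxy)propyl]benzene-1,3-diol
Product: 12 5-[(R)-2-hydroxypropyl]benzene-1,3-diol
Conditions: H2 (1 atm), 10% Pd/C, EtOH, rt
Reagents that add atoms: none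
Why: Hydrogenolysis of the benzyl alkyl ether frees the carbinol before the phenols are capped, so no oxidative or acidic deprotection is ever run beside the electron-rich dialkoxyarene; the homobenzylic C–O bond and the resorcinol ring are not reduced at one atmosphere, and 11 must be freed of sulfur residues from step 6 first.

Step 8
Reactants: 12 5-[(R)-2-hydroxypropyl]benzene-1,3-diol
Product: 13 (R)-1-[3,5-bis(benzyloxy)phenyl]propan-2-ol
Conditions: benzyl bromide (2.2 equiv), K2CO3, acetone, reflux
Reagents that add atoms: benzyl bromide, BrCc1ccccc1
Why: Williamson etherification under carbonate: only the phenols are acidic enough to be deprotonated by K2CO3, so the secondary alcohol should stay free, the same chemoselectivity that serves for 3,5-dihydroxybenzyl alcohol.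

Step 9
Reactants: 2 methyl (R)-3-(benzyloxy)butanoate
Product: 14 (R)-3-(benzyloxy)butanoic acid
Conditions: LiOH·H2O, THF/H2O, 0 °C to rt; then 1 M HCl
Reagents that add atoms: lithium hydroxide, [Li+].[OH-]
Why: Ester saponification at low temperature; the β-alkoxy group is a poor leaving group, so elimination to crotonate should stay minor and the stereocentre is untouched.

Step 10
Reactants: 13 (R)-1-[3,5-bis(benzyloxy)phenyl]propan-2-ol; 14 (R)-3-(benzyloxy)butanoic acid
Product: 15 (R)-1-[3,5-bis(benzyloxy)phenyl]propan-2-yl (R)-3-(benzyloxy)butanoate
Conditions: EDC·HCl, DMAP (0.2 equiv), CH2Cl2, 0 °C to rt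
Reagents that add atoms: none
Why: Steglich-type carbodiimide esterification with DMAP as acyl-transfer catalyst joins units 3 and 4 before the ring C carboxyl exists, which rules out lactonisation later; both stereocentres are spectators.

Step 11
Reactants: 15 (R)-1-[3,5-bis(benzyloxy)phenyl]propan-2-yl (R)-3-(benzyloxy)butanoate
Product: 17 (R)-1-[3,5-bis(benzyloxy)-2-formylphenyl]propan-2-yl (R)-3-(benzyloxy)butanoate, via iminium chloride 16 (not isolated)
Conditions: POCl3 (1.5 equiv), DMF, 0 to 50 °C; then aq. NaOAc
Reagents that add atoms: N,N-dimethylformamide, CN(C)C=O; water, O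
Why: Vilsmeier–Haack formylation: the chloroiminium ion should attack the only activated arene at the position para to one benzyloxy group and ortho to the side chain, the site between the two ethers being shielded on both sides, as in the formylation of 3,5-dialkoxytoluenes; hydrolysis of iminium salt 16 gives the aldehyde.

Step 12
Reactants: 17 (R)-1-[3,5-bis(benzyloxy)-2-formylphenyl]propan-2-yl (R)-3-(benzyloxy)butanoate
Product: 18 2,4-bis(benzyloxy)-6-[(R)-2-{[(R)-3-(benzyloxy)butanoyl]oxy}propyl]benzoic acid
Conditions: NaClO2, NaH2PO4, 2-methyl-2-butene, t-BuOH/THF/H2O, 0 °C to rt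
Reagents that add atoms: sodium chlorite, [Na+].[O-]Cl=O
Why: Pinnick oxidation converts the hindered aryl aldehyde into the acid under buffered conditions that leave esters and benzyl ethers alone, with 2-methyl-2-butene trapping HOCl before it can chlorinate the electron-rich ring.

Step 13
Reactants: 18 2,4-bis(benzyloxy)-6-[(R)-2-{[(R)-3-(benzyloxy)butanoyl]oxy}propyl]benzoic acid; 19 tert-butyl (S)-3-hydroxybutanoate
Product: 20 (R)-4-(tert-butoxy)-4-oxobutan-2-yl 2,4-bis(benzyloxy)-6-[(R)-2-{[(R)-3-(benzyloxy)butanoyl]oxy}propyl]benzoate
Conditions: PPh3, DIAD, 19 (1.5 equiv), THF, 0 °C to rt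
Reagents that add atoms: none
Why: Mitsunobu esterification: the hydroxyl of 19 is activated as an alkoxyphosphonium ion and displaced by the carboxylate of 18 in an SN2 step, so the hindered carboxyl carbon is never attacked and the S carbinol is inverted to the R configuration of unit 2.

Step 14
Reactants: 20 (R)-4-(tert-butoxy)-4-oxobutan-2-yl 2,4-bis(benzyloxy)-6-[(R)-2-{[(R)-3-(benzyloxy)butanoyl]oxy}propyl]benzoate
Product: 21 (R)-3-({2,4-bis(benzyloxy)-6-[(R)-2-{[(R)-3-(benzyloxy)butanoyl]oxy}propyl]benzoyl}oxy)butanoic acid
Conditions: CF3CO2H/CH2Cl2 (1:4), Et3SiH, 0 °C to rt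
Reagents that add atoms: none
Why: Acidolysis of the tert-butyl ester by loss of the tert-butyl cation, which Et3SiH reduces before it can alkylate the arene, frees the acid without base, which would eliminate the β-aroyloxy group; aryl benzyl ethers and the other esters should tolerate dilute CF3CO2H at this temperature.

Step 15
Reactants: 21 (R)-3-({2,4-bis(benzyloxy)-6-[(R)-2-{[(R)-3-(benzyloxy)butanoyl]oxy}propyl]benzoyl}oxy)butanoic acid; 13 (R)-1-[3,5-bis(benzyloxy)phenyl]propan-2-ol
Product: 22 (R)-1-[3,5-bis(benzyloxy)phenyl]propan-2-yl (R)-3-({2,4-bis(benzyloxy)-6-[(R)-2-{[(R)-3-(benzyloxy)butanoyl]oxy}propyl]benzoyl}oxy)butanoate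
Conditions: EDC·HCl, DMAP (0.1 equiv), CH2Cl2, −10 °C to rt
Reagents that add atoms: none
Why: Carbodiimide esterification of the unhindered aliphatic acid with the secondary alcohol of 13 forms the last ester; low temperature and a small DMAP charge should limit E1cB loss of the aroyloxy group from the activated acid, and no stereocentre is touched.

Step 16
Reactants: 22 (R)-1-[3,5-bis(benzyloxy)phenyl]propan-2-yl (R)-3-({2,4-bis(benzyloxy)-6-[(R)-2-{[(R)-3-(benzyloxy)butanoyl]oxy}propyl]benzoyl}oxy)butanoate
Product: 23 Hansforester J, (R)-1-(3,5-dihydroxyphenyl)propan-2-yl (R)-3-({2,4-dihydroxy-6-[(R)-2-{[(R)-3-hydroxybutanoyl]oxy}propyl]benzoyl}oxy)butanoate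
Conditions: H2 (1 atm), 10% Pd/C, THF/EtOAc, rt
Reagents that add atoms: none
Why: Hydrogenolysis of the four aryl benzyl ethers and the one alkyl benzyl ether in a neutral aprotic solvent; the three ester C–O bonds are homobenzylic or aliphatic and are not cleaved, so the target should be released without acid or base.

## Compound list

1 | methyl (R)-3-hydroxybutanoate | C[C@@H](O)CC(=O)OC | starting material
2 | methyl (R)-3-(benzyloxy)butanoate | C[C@@H](OCc1ccccc1)CC(=O)OC | intermediate
3 | (R)-3-(benzyloxy)butanal | C[C@@H](OCc1ccccc1)CC=O | intermediate
4 | 1-(triphenylphosphoranylidene)propan-2-one | CC(=O)C=P(c1ccccc1)(c1ccccc1)c1ccccc1 | starting material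
5 | (R,E)-6-(benzyloxy)hept-3-en-2-one | CC(=O)/C=C/C[C@@H](C)OCc1ccccc1 | intermediate
6 | dimethyl malonate | COC(=O)CC(=O)OC | starting material
7 | dimethyl 2-[(2R)-2-(benzyloxy)-6-oxoheptan-4-yl]propanedioate (Michael adduct, not isolated) | COC(=O)C(C(=O)OC)C(CC(C)=O)C[C@@H](C)OCc1ccccc1 | intermediate
8 | methyl 6-[(R)-2-(benzyloxy)propyl]-2,4-dioxocyclohexane-1-carboxylate (ring stereocentres unassigned) | COC(=O)C1C(C[C@@H](C)OCc2ccccc2)CC(=O)CC1=O | intermediate
9 | 6-[(R)-2-(benzyloxy)propyl]-2,4-dioxocyclohexane-1-carboxylic acid (keto acid, not isolated) | OC(=O)C1C(C[C@@H](C)OCc2ccccc2)CC(=O)CC1=O | intermediate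
10 | 5-[(R)-2-(benzyloxy)propyl]cyclohexane-1,3-dione | O=C1CC(C[C@@H](C)OCc2ccccc2)CC(=O)C1 | intermediate
11 | 5-[(R)-2-(benzyloxy)propyl]benzene-1,3-diol | Oc1cc(O)cc(C[C@@H](C)OCc2ccccc2)c1 | intermediate
12 | 5-[(R)-2-hydroxypropyl]benzene-1,3-diol | C[C@@H](O)Cc1cc(O)cc(O)c1 | intermediate
13 | (R)-1-[3,5-bis(benzyloxy)phenyl]propan-2-ol | C[C@@H](O)Cc1cc(OCc2ccccc2)cc(OCc2ccccc2)c1 | intermediate
14 | (R)-3-(benzyloxy)butanoic acid | C[C@@H](OCc1ccccc1)CC(=O)O | intermediate
15 | (R)-1-[3,5-bis(benzyloxy)phenyl]propan-2-yl (R)-3-(benzyloxy)butanoate | C[C@H](Cc1cc(OCc2ccccc2)cc(OCc2ccccc2)c1)OC(=O)C[C@@H](C)OCc1ccccc1 | intermediate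
16 | {2,4-bis(benzyloxy)-6-[(R)-2-{[(R)-3-(benzyloxy)butanoyl]oxy}propyl]benzylidene}dimethyliminium chloride (not isolated) | C[C@H](Cc1cc(OCc2ccccc2)cc(OCc2ccccc2)c1C=[N+](C)C)OC(=O)C[C@@H](C)OCc1ccccc1.[Cl-] | intermediate
17 | (R)-1-[3,5-bis(benzyloxy)-2-formylphenyl]propan-2-yl (R)-3-(benzyloxy)butanoate | C[C@H](Cc1cc(OCc2ccccc2)cc(OCc2ccccc2)c1C=O)OC(=O)C[C@@H](C)OCc1ccccc1 | intermediate
18 | 2,4-bis(benzyloxy)-6-[(R)-2-{[(R)-3-(benzyloxy)butanoyl]oxy}propyl]benzoic acid | C[C@H](Cc1cc(OCc2ccccc2)cc(OCc2ccccc2)c1C(=O)O)OC(=O)C[C@@H](C)OCc1ccccc1 | intermediate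
19 | tert-butyl (S)-3-hydroxybutanoate | C[C@H](O)CC(=O)OC(C)(C)C | starting material
20 | (R)-4-(tert-butoxy)-4-oxobutan-2-yl 2,4-bis(benzyloxy)-6-[(R)-2-{[(R)-3-(benzyloxy)butanoyl]oxy}propyl]benzoate | CC(C)(C)OC(=O)C[C@@H](C)OC(=O)c1c(OCc2ccccc2)cc(OCc2ccccc2)cc1C[C@@H](C)OC(=O)C[C@@H](C)OCc1ccccc1 | intermediate
21 | (R)-3-({2,4-bis(benzyloxy)-6-[(R)-2-{[(R)-3-(benzyloxy)butanoyl]oxy}propyl]benzoyl}oxy)butanoic acid | OC(=O)C[C@@H](C)OC(=O)c1c(OCc2ccccc2)cc(OCc2ccccc2)cc1C[C@@H](C)OC(=O)C[C@@H](C)OCc1ccccc1 | intermediate
22 | (R)-1-[3,5-bis(benzyloxy)phenyl]propan-2-yl (R)-3-({2,4-bis(benzyloxy)-6-[(R)-2-{[(R)-3-(benzyloxy)butanoyl]oxy}propyl]benzoyl}oxy)butanoate | C[C@H](Cc1cc(OCc2ccccc2)cc(OCc2ccccc2)c1)OC(=O)C[C@@H](C)OC(=O)c1c(OCc2ccccc2)cc(OCc2ccccc2)cc1C[C@@H](C)OC(=O)C[C@@H](C)OCc1ccccc1 | intermediate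
23 | Hansforester J | C[C@H](Cc1cc(O)cc(O)c1)OC(=O)C[C@@H](C)OC(=O)c1c(O)cc(O)cc1C[C@@H](C)OC(=O)C[C@@H](C)O | target

## Step count and risk

Total step count: 16. Longest linear sequence: 15 steps, from 1 to 23 through steps 1 to 8 and 10 to 16; step 9 is a one-step branch from 2. Alcohol 13 is used twice, in steps 10 and 15.

Steps least certain to work:

Step 4 (key step). The most likely failure is γ-deprotonation of the enone followed by vinylogous loss of benzyloxide before the conjugate addition, or arrest at the open-chain Michael stage if the Claisen closure is slow. The fallback sets out from aldehyde 3 and returns at 8; it exchanges the roles of the two partners. Wittig reaction of 3 with methyl (triphenylphosphoranylidene)acetate in CH2Cl2 should give methyl (R,E)-5-(benzyloxy)hex-2-enoate F1. Its γ-hydrogens are far less acidic than those of an enone, so elimination should be suppressed. Methyl acetoacetate and NaOMe in refluxing MeOH should then add to F1 to give dimethyl 2-acetyl-3-[(R)-2-(benzyloxy)propyl]pentanedioate F2, not isolated. In F2 the acetyl methyl group condenses onto the remote ester to close the same ring and deliver 8.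

Step 6. Iodination and oxidation at C2 between the two carbonyls may compete with the productive iodination at C4, and the electron-rich product may be iodinated on the ring, so the aromatisation may be slow or over-oxidise. The fallback sets out from 10 and returns at 12, bypassing 11, with a regiocontrolled dehydrogenation. Benzyl alcohol with catalytic TsOH in toluene under water removal should give the vinylogous ester 3-(benzyloxy)-5-[(R)-2-(benzyloxy)propyl]cyclohex-2-en-1-one F3. Kinetic deprotonation at C6 with LiN(i-Pr)2 at −78 °C and trapping with PhSeBr should give 3-(benzyloxy)-5-[(R)-2-(benzyloxy)propyl]-6-(phenylselanyl)cyclohex-2-en-1-one F4. Oxidation with H2O2 and syn elimination of the selenoxide, followed by tautomerisation, should give 3-(benzyloxy)-5-[(R)-2-(benzyloxy)propyl]phenol F5. Hydrogenolysis of both benzyl groups over Pd/C then gives 12.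

Step 13. Elimination of the activated β-hydroxy ester to the crotonate may outrun displacement by the bulky carboxylate. The fallback sets out from 18 and returns at 20; it activates the acid instead of the alcohol and proceeds with retention. Oxalyl chloride with catalytic DMF should give 2,4-bis(benzyloxy)-6-[(R)-2-{[(R)-3-(benzyloxy)butanoyl]oxy}propyl]benzoyl chloride F7. F7 is then heated with purchased tert-butyl (R)-3-hydroxybutanoate F8, the enantiomer of 19, in pyridine with DMAP to give 20.

Step 15. The aroyloxy group may be lost by E1cB elimination from the activated acyl intermediate, which would split the chain into a crotonate and acid 18. The fallback sets out from 13 and 18 and returns at 22; it forms the unit 1–unit 2 ester first and closes the chain at the aryl ester. Heating 13 with 2,2,6-trimethyl-4H-1,3-dioxin-4-one in xylene should give (R)-1-[3,5-bis(benzyloxy)phenyl]propan-2-yl 3-oxobutanoate F9. Noyori hydrogenation of F9 with RuCl2[(S)-BINAP] should give (R)-1-[3,5-bis(benzyloxy)phenyl]propan-2-yl (S)-3-hydroxybutanoate F10 under catalyst control. Mitsunobu reaction of F10 with 18 (PPh3, DIAD) then inverts the new carbinol and gives 22.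

Step 11. Formylation ortho to the branched side chain may be slow, and forcing it with heat may cause chloride-assisted loss of a benzyl group or some attack at the position between the two ethers. The fallback sets out from 15 and returns at 18, bypassing 17; it uses halogenation and carbonylation in place of formylation and oxidation. N-Bromosuccinimide in MeCN at 0 °C, a small electrophile with a strong preference for the position para to an ether, should give (R)-1-[3,5-bis(benzyloxy)-2-bromophenyl]propan-2-yl (R)-3-(benzyloxy)butanoate F6. Hydroxycarbonylation of F6 with Pd(OAc)2 and Xantphos under CO (1 atm) with water and i-Pr2NEt in dioxane at 90 °C then gives 18.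

## Further compounds

F1 | step 4 | methyl (R,E)-5-(benzyloxy)hex-2-enoate | COC(=O)/C=C/C[C@@H](C)OCc1ccccc1
F2 | step 4 | dimethyl 2-acetyl-3-[(R)-2-(benzyloxy)propyl]pentanedioate | COC(=O)CC(C[C@@H](C)OCc1ccccc1)C(C(C)=O)C(=O)OC
F3 | step 6 | 3-(benzyloxy)-5-[(R)-2-(benzyloxy)propyl]cyclohex-2-en-1-one | O=C1C=C(OCc2ccccc2)CC(C[C@@H](C)OCc2ccccc2)C1
F4 | step 6 | 3-(benzyloxy)-5-[(R)-2-(benzyloxy)propyl]-6-(phenylselanyl)cyclohex-2-en-1-one | O=C1C=C(OCc2ccccc2)CC(C[C@@H](C)OCc2ccccc2)C1[Se]c1ccccc1
F5 | step 6 | 3-(benzyloxy)-5-[(R)-2-(benzyloxy)propyl]phenol | Oc1cc(OCc2ccccc2)cc(C[C@@H](C)OCc2ccccc2)c1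
F6 | step 11 | (R)-1-[3,5-bis(benzyloxy)-2-bromophenyl]propan-2-yl (R)-3-(benzyloxy)butanoate | C[C@H](Cc1cc(OCc2ccccc2)cc(OCc2ccccc2)c1Br)OC(=O)C[C@@H](C)OCc1ccccc1
F7 | step 13 | 2,4-bis(benzyloxy)-6-[(R)-2-{[(R)-3-(benzyloxy)butanoyl]oxy}propyl]benzoyl chloride | C[C@H](Cc1cc(OCc2ccccc2)cc(OCc2ccccc2)c1C(=O)Cl)OC(=O)C[C@@H](C)OCc1ccccc1
F8 | step 13 | tert-butyl (R)-3-hydroxybutanoate | C[C@@H](O)CC(=O)OC(C)(C)C
F9 | step 15 | (R)-1-[3,5-bis(benzyloxy)phenyl]propan-2-yl 3-oxobutanoate | C[C@H](Cc1cc(OCc2ccccc2)cc(OCc2ccccc2)c1)OC(=O)CC(C)=O
F10 | step 15 | (R)-1-[3,5-bis(benzyloxy)phenyl]propan-2-yl (S)-3-hydroxybutanoate | C[C@H](Cc1cc(OCc2ccccc2)cc(OCc2ccccc2)c1)OC(=O)C[C@H](C)O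
A1 | alternative 1 | 3,5-bis(benzyloxy)-2-iodophenyl trifluoromethanesulfonate | O=S(=O)(Oc1cc(OCc2ccccc2)cc(OCc2ccccc2)c1I)C(F)(F)F
A2 | alternative 1 | (R)-3-(tert-butyldimethylsilyloxy)-1-methoxy-1-(trimethylsilyloxy)but-1-ene | C[C@@H](O[Si](C)(C)C(C)(C)C)C=C(OC)O[Si](C)(C)C
A3 | alternative 1 | 3,5-bis(benzyloxy)-8-[(R)-1-(tert-butyldimethylsilyloxy)ethyl]-7-methoxy-7-(trimethylsilyloxy)bicyclo[4.2.0]octa-1,3,5-triene | C[C@@H](O[Si](C)(C)C(C)(C)C)C1c2cc(OCc3ccccc3)cc(OCc3ccccc3)c2C1(OC)O[Si](C)(C)C
A4 | alternative 1 | methyl 2,4-bis(benzyloxy)-6-[(R)-2-(tert-butyldimethylsilyloxy)propyl]benzoate | COC(=O)c1c(OCc2ccccc2)cc(OCc2ccccc2)cc1C[C@@H](C)O[Si](C)(C)C(C)(C)C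
A5 | alternative 2 | (R)-1-[3,5-bis(benzyloxy)-2-iodophenyl]propan-2-yl (R)-3-(benzyloxy)butanoate | C[C@H](Cc1cc(OCc2ccccc2)cc(OCc2ccccc2)c1I)OC(=O)C[C@@H](C)OCc1ccccc1
A6 | alternative 2 | (R)-1-[3,5-bis(benzyloxy)phenyl]propan-2-yl (R)-3-hydroxybutanoate | C[C@H](Cc1cc(OCc2ccccc2)cc(OCc2ccccc2)c1)OC(=O)C[C@@H](C)O
A7 | alternative 2 | pentabenzyl ether of Hansforester J (identical with 22) | C[C@H](Cc1cc(OCc2ccccc2)cc(OCc2ccccc2)c1)OC(=O)C[C@@H](C)OC(=O)c1c(OCc2ccccc2)cc(OCc2ccccc2)cc1C[C@@H](C)OC(=O)C[C@@H](C)OCc1ccccc1
A8 | alternative 3 | 3-[(R)-2-(tert-butyldimethylsilyloxy)propyl]cyclobut-2-en-1-one | C[C@H](CC1=CC(=O)C1)O[Si](C)(C)C(C)(C)C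
A9 | alternative 3 | (triisopropylsilyloxy)acetylene | C#CO[Si](C(C)C)(C(C)C)C(C)C
A10 | alternative 3 | 3-[(R)-2-(tert-butyldimethylsilyloxy)propyl]-5-(triisopropylsilyloxy)phenol | C[C@H](Cc1cc(O)cc(O[Si](C(C)C)(C(C)C)C(C)C)c1)O[Si](C)(C)C(C)(C)C
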